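**Strategy.** The plan removes one atom from the central ring B. This is C4, the oxygen-bearing carbon between the bridge-bearing carbons C3 and C5. The remaining chain C3–C2(O)–C1(COPr)–C6(O)–C5 is a symmetric triacylmethane whose outer acyl groups are 3-arylpropanoyl arms, so both CH2 bridges to rings A and C already exist. In one operation, polylithiation and dimethyl carbonate form C3–C4 and C4–C5 and aromatise ring B. The precursor is a centrally acylated tetrahydrocurcuminoid with benzyl-protected terminal rings. Its butyryl carbonyl is masked as the methyl enol ether, because a free butyryl group would offer a third, equally acidic α-CH2 and spoil the site selectivity.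

Key step: step 6

Numbering: in ring B, C1 carries the butyryl group, C2/C4/C6 the hydroxyl groups and C3/C5 the bridges. Rings A and C are the terminal rings.
Assumption: the two boron chelates of step 3 are drawn in their simplest form, with two butoxy ligands on boron. The real mixture from B2O3 and B(OnBu)3 holds related borate chelates that react alike.
Remark: β-dicarbonyl compounds are drawn as keto tautomers. The two unisolated intermediates of step 6 exist as lithium salts and are listed in neutral form. Their enol ether geometry and one transient sp3 centre are undefined and disappear in the product. The target has no stereocentre.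
Design remark: the butyryl groups of rings A and C are added after the key step, because two more enolisable ketones would compete for base and carbonate.

Step 1
Reactants: 1 2-methylphloroglucinol (2-methylbenzene-1,3,5-triol)
Product: 3 2,4,6-trihydroxy-3-methylbenzaldehyde, via aryl iminium chloride 2 (not isolated)
Conditions: POCl3 (1.1 equiv), DMF (1.2 equiv), EtOAc, 0 °C → rt; then H2O, 50 °C
Reagents that add atoms: N,N-dimethylformamide, CN(C)C=O; water, O
Why: Vilsmeier–Haack formylation: the two free ring carbons of 1 are equivalent by symmetry, the iminium group of 2 deactivates the ring against a second attack, and warm water hydrolyses 2 to the aldehyde.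

Step 2
Reactants: 3 2,4,6-trihydroxy-3-methylbenzaldehyde; 4 benzyl bromide
Product: 5 2,4,6-tris(benzyloxy)-3-methylbenzaldehyde
Conditions: BnBr (3.6 equiv), K2CO3 (4.5 equiv), DMF, 60 °C
Reagents that add atoms: benzyl bromide (4), BrCc1ccccc1
Why: Threefold Williamson ether synthesis: the formyl group lowers the carbon nucleophilicity of the ring so that O-benzylation should outrun C-benzylation, and excess carbonate in warm DMF also reaches the two hydrogen-bonded ortho hydroxyl groups.

Step 3
Reactants: 6 acetylacetone; 5 2,4,6-tris(benzyloxy)-3-methylbenzaldehyde (two equivalents)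
Product: 9 (1E,6E)-1,7-bis[2,4,6-tris(benzyloxy)-3-methylphenyl]hepta-1,6-diene-3,5-dione, via dibutoxyboron acetylacetonate 7 (not isolated), via boron chelate of the dienone 8 (not isolated)
Conditions: B2O3, B(OnBu)3, EtOAc, 70 °C; then 5, n-BuNH2 (cat., slow addition), 70 °C; then 1 M aq HCl, 60 °C
Reagents that add atoms: none
Why: Boron-chelate-directed twofold aldol condensation, the standard curcuminoid synthesis: chelation in 7 blocks the central carbon against Knoevenagel condensation and acidifies the methyl groups, the amine activates 5 as its imine, and E1cB loss of water (taken up by the borate) should give the more stable E,E-dienone, which dilute acid sets free from 8.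

Step 4
Reactants: 9 (1E,6E)-1,7-bis[2,4,6-tris(benzyloxy)-3-methylphenyl]hepta-1,6-diene-3,5-dione
Product: 10 1,7-bis[2,4,6-tris(benzyloxy)-3-methylphenyl]heptane-3,5-dione
Conditions: H2 (4 bar), RhCl(PPh3)3 (5 mol %), toluene/EtOH, 50 °C
Reagents that add atoms: none
Why: Homogeneous catalytic hydrogenation with RhCl(PPh3)3 saturates the two disubstituted enone C=C bonds and has no pathway for hydrogenolysis of aryl benzyl ethers or for ketone reduction, both of which would threaten over Pd.

Step 5
Reactants: 10 1,7-bis[2,4,6-tris(benzyloxy)-3-methylphenyl]heptane-3,5-dione; 11 trimethyl orthobutyrate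
Product: 12 4-(1-methoxybutylidene)-1,7-bis[2,4,6-tris(benzyloxy)-3-methylphenyl]heptane-3,5-dione (the methyl enol ether of 4-butanoyl-1,7-bis[2,4,6-tris(benzyloxy)-3-methylphenyl]heptane-3,5-dione, same carbon skeleton)
Conditions: 11 (3 equiv), Ac2O (4 equiv), 120 °C, MeOAc distilled off; rapid filtration through neutral alumina
Reagents that add atoms: trimethyl orthobutyrate (11), CCCC(OC)(OC)OC
Why: Claisen-type orthoester condensation of an active methylene compound: Ac2O ionises 11 to the dimethoxycarbenium ion, the enol of 10 attacks it through its central carbon and loss of methanol gives the push–pull enol ether, so the mask sits on the butyryl carbon only (that carbon arrives at the orthoester level) and no E/Z isomers arise because the two acyl groups are identical.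

Step 6
Reactants: 12 4-(1-methoxybutylidene)-1,7-bis[2,4,6-tris(benzyloxy)-3-methylphenyl]heptane-3,5-dione; 13 dimethyl carbonate
Product: 16 1-(2,4,6-trihydroxy-3,5-bis{[2,4,6-tris(benzyloxy)-3-methylphenyl]methyl}phenyl)butan-1-one, via lithiated diketo ester 14 (not isolated), via ring B aryl enol ether 15 (not isolated)
Conditions: LiN(i-Pr)2 (3.2 equiv), THF, −78 → 0 °C; 13 (1.0 equiv), −78 → −20 °C; LiN(i-Pr)2 (2.0 equiv), −78 °C → rt; then 1 M aq HCl, THF, 0 °C → rt
Reagents that add atoms: dimethyl carbonate (13), COC(=O)OC; water, O
Why: Proposed new method: the first two equivalents of base take the acidic γ-hydrogen of the push–pull enol ether and one arm α-hydrogen, giving a β-diketonate dianion whose only hard carbanion is C3, and this carbon attacks dimethyl carbonate and forms C3–C4 (14, deprotonated at once by the spare base). The second charge of base metalates C5, which adds to the ester carbonyl C4 and expels methoxide; this closes ring B in a 6-(enolendo)-exo-trig Claisen step that aromatisation to the trilithium salt of 15 makes irreversible, and dilute acid then hydrolyses the electron-rich aryl enol ether to the C1 butyryl group. The closest known reaction types are the terminal C-acylation of β-diketone dianions by carbonates and esters and the base-induced Claisen cyclisation of polyketo esters to acylphloroglucinols; new are the use of one carbonate carbon as a double electrophile in one flask and a closing nucleophile activated by only one carbonyl group, which is why an amide base and not an alkoxide is needed. No stereocentre is formed. Site selectivity between the arms and the butyryl chain is secured by the mask: after the first deprotonation the butyryl α-carbon is the vinylic γ-end of a stabilised diketonate, many pK units less reactive than a terminal carbanion and without a second acidic hydrogen, while the two arms are equivalent by symmetry, so either may react first. Carbon against oxygen acylation follows from the terminal carbanion being the most basic site, and double acylation and lactonisation are held back by using one equivalent of the sluggish carbonate, consuming it before C5 is metalated and keeping 14 cold until the extra base is present.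

Step 7
Reactants: 16 1-(2,4,6-trihydroxy-3,5-bis{[2,4,6-tris(benzyloxy)-3-methylphenyl]methyl}phenyl)butan-1-one
Product: 17 1-{2,4,6-trihydroxy-3,5-bis[(2,4,6-trihydroxy-3-methylphenyl)methyl]phenyl}butan-1-one
Conditions: H2 (1 atm), 10% Pd/C, THF/MeOH, rt; filtration under argon, used at once
Reagents that add atoms: none
Why: Heterogeneous hydrogenolysis of six aryl benzyl ethers under neutral conditions leaves the diarylmethane bridges and the strongly hydrogen-bonded aryl ketone untouched and avoids the acid or base that could redistribute the bridges.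

Step 8
Reactants: 17 1-{2,4,6-trihydroxy-3,5-bis[(2,4,6-trihydroxy-3-methylphenyl)methyl]phenyl}butan-1-one; 18 butyryl chloride
Product: 19 1-{3,5-bis[(3-butanoyl-2,4,6-trihydroxy-5-methylphenyl)methyl]-2,4,6-trihydroxyphenyl}butan-1-one (CNP0296563.0)
Conditions: 18 (2.3 equiv), AlCl3 (10 equiv), CH2Cl2/MeNO2, 0 °C → rt, argon sweep; then ice, 1 M aq HCl
Reagents that add atoms: butyryl chloride (18), CCCC(Cl)=O
Why: Twofold Friedel–Crafts acylation: rings A and C each have exactly one unsubstituted carbon, ortho to two hydroxyl groups and para to the third, whereas ring B is fully substituted and deactivated by its ketone, so the regiochemistry is unambiguous and any phenol ester formed on the way should shift to carbon (Fries) or be cleaved in the work-up.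

Compound list
1 | 2-methylphloroglucinol | Cc1c(O)cc(O)cc1O | starting material
2 | (2,4,6-trihydroxy-3-methylbenzylidene)dimethylammonium chloride | C[N+](C)=Cc1c(O)c(C)c(O)cc1O.[Cl-] | intermediate
3 | 2,4,6-trihydroxy-3-methylbenzaldehyde | O=Cc1c(O)c(C)c(O)cc1O | intermediate
4 | benzyl bromide | BrCc1ccccc1 | starting material
5 | 2,4,6-tris(benzyloxy)-3-methylbenzaldehyde | O=Cc1c(OCc2ccccc2)c(C)c(OCc2ccccc2)cc1OCc1ccccc1 | intermediate
6 | acetylacetone | CC(=O)CC(C)=O | starting material
7 | dibutoxyboron acetylacetonate | CCCCO[B-]1(OCCCC)OC(C)=CC(C)=[O+]1 | intermediate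
8 | dibutoxyboron chelate of dienone 9 | CCCCO[B-]1(OCCCC)OC(/C=C/c2c(OCc3ccccc3)c(C)c(OCc3ccccc3)cc2OCc2ccccc2)=CC(/C=C/c2c(OCc3ccccc3)c(C)c(OCc3ccccc3)cc2OCc2ccccc2)=[O+]1 | intermediate
9 | (1E,6E)-1,7-bis[2,4,6-tris(benzyloxy)-3-methylphenyl]hepta-1,6-diene-3,5-dione | O=C(/C=C/c1c(OCc2ccccc2)c(C)c(OCc2ccccc2)cc1OCc1ccccc1)CC(=O)/C=C/c1c(OCc2ccccc2)c(C)c(OCc2ccccc2)cc1OCc1ccccc1 | intermediate
10 | 1,7-bis[2,4,6-tris(benzyloxy)-3-methylphenyl]heptane-3,5-dione | O=C(CCc1c(OCc2ccccc2)c(C)c(OCc2ccccc2)cc1OCc1ccccc1)CC(=O)CCc1c(OCc2ccccc2)c(C)c(OCc2ccccc2)cc1OCc1ccccc1 | intermediate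
11 | trimethyl orthobutyrate (1,1,1-trimethoxybutane) | CCCC(OC)(OC)OC | starting material
12 | 4-(1-methoxybutylidene)-1,7-bis[2,4,6-tris(benzyloxy)-3-methylphenyl]heptane-3,5-dione | CCCC(OC)=C(C(=O)CCc1c(OCc2ccccc2)c(C)c(OCc2ccccc2)cc1OCc1ccccc1)C(=O)CCc1c(OCc2ccccc2)c(C)c(OCc2ccccc2)cc1OCc1ccccc1 | intermediate
13 | dimethyl carbonate | COC(=O)OC | starting material
14 | methyl 5-methoxy-3-oxo-2-{[2,4,6-tris(benzyloxy)-3-methylphenyl]methyl}-4-{3-[2,4,6-tris(benzyloxy)-3-methylphenyl]propanoyl}oct-4-enoate (present as lithium polyenolate) | CCCC(OC)=C(C(=O)CCc1c(OCc2ccccc2)c(C)c(OCc2ccccc2)cc1OCc1ccccc1)C(=O)C(Cc1c(OCc2ccccc2)c(C)c(OCc2ccccc2)cc1OCc1ccccc1)C(=O)OC | intermediate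
15 | 2-(1-methoxybut-1-en-1-yl)-4,6-bis{[2,4,6-tris(benzyloxy)-3-methylphenyl]methyl}benzene-1,3,5-triol (present as trilithium salt) | CCC=C(OC)c1c(O)c(Cc2c(OCc3ccccc3)c(C)c(OCc3ccccc3)cc2OCc2ccccc2)c(O)c(Cc2c(OCc3ccccc3)c(C)c(OCc3ccccc3)cc2OCc2ccccc2)c1O | intermediate
16 | 1-(2,4,6-trihydroxy-3,5-bis{[2,4,6-tris(benzyloxy)-3-methylphenyl]methyl}phenyl)butan-1-one | CCCC(=O)c1c(O)c(Cc2c(OCc3ccccc3)c(C)c(OCc3ccccc3)cc2OCc2ccccc2)c(O)c(Cc2c(OCc3ccccc3)c(C)c(OCc3ccccc3)cc2OCc2ccccc2)c1O | intermediate
17 | 1-{2,4,6-trihydroxy-3,5-bis[(2,4,6-trihydroxy-3-methylphenyl)methyl]phenyl}butan-1-one | CCCC(=O)c1c(O)c(Cc2c(O)c(C)c(O)cc2O)c(O)c(Cc2c(O)c(C)c(O)cc2O)c1O | intermediate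
18 | butyryl chloride | CCCC(Cl)=O | starting material
19 | 1-{3,5-bis[(3-butanoyl-2,4,6-trihydroxy-5-methylphenyl)methyl]-2,4,6-trihydroxyphenyl}butan-1-one (CNP0296563.0) | CCCC(=O)c1c(O)c(C)c(O)c(Cc2c(O)c(Cc3c(O)c(C)c(O)c(C(=O)CCC)c3O)c(O)c(C(=O)CCC)c2O)c1O | target

Total step count: 8. Longest linear sequence: 8 steps (1 → 19).

Steps most likely to fail

1. Step 6. Several processes could spoil this step.
- Metalation of the second arm may stay incomplete.
- A second carbonate molecule may be taken up before closure.
- Closure may run through an enolate oxygen (lactonisation to a 4-hydroxy-2-pyranone) or through the vinylogous γ-carbon of the mask.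
- The closure may stall because the ester sits in the flask as its unreactive β-keto ester enolate.

The fallback uses known chemistry and buys ring B instead of building it. Setting out from 5, NaBH4 in THF/MeOH reduces the aldehyde to [2,4,6-tris(benzyloxy)-3-methylphenyl]methanol F1. Two equivalents of F1 are added slowly to commercial 2,4,6-trihydroxybutyrophenone (CCCC(=O)c1c(O)cc(O)cc1O) with catalytic Sc(OTf)3 in MeCN/CH2Cl2 at −20 °C. This is a Friedel–Crafts benzylation of both free ring carbons by a highly stabilised benzylic cation, and it comes back to the route at 16.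

2. Step 8. Ipso-protonation of the very electron-rich terminal rings under AlCl3/HCl could cleave and redistribute the CH2 bridges. The reaction could also stall after one acylation, and the polyphenol could suffer air oxidation during handling. The fallback is a Houben–Hoesch acylation. Setting out from 17, butyronitrile, ZnCl2 and dry HCl in Et2O at 0 °C deliver a nitrilium electrophile to the same two carbons. The bis-hydrochloride of 1-{3,5-bis[(3-butanimidoyl-2,4,6-trihydroxy-5-methylphenyl)methyl]-2,4,6-trihydroxyphenyl}butan-1-one F2 should precipitate and so leave the acidic solution. Brief warming in water hydrolyses both ketimine groups and comes back to the route at 19.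

3. Step 5. The orthoester could be lost by elimination to its ketene acetal. O-acetylation or O-methylation of the enol could occur in place of C–C bond formation, and the mask could hydrolyse on isolation. The fallback changes both the electrophile and the mask.
- N,N-dimethylbutanamide is O-methylated with Me2SO4 to 1-methoxy-N,N-dimethylbutan-1-iminium methyl sulfate F3.
- NaOMe in MeOH converts this salt into 1,1-dimethoxy-N,N-dimethylbutan-1-amine F4.
- Setting out from 10, heating with F4 in toluene at 90 °C (neutral amide acetal condensation) should give 4-[1-(dimethylamino)butylidene]-1,7-bis[2,4,6-tris(benzyloxy)-3-methylphenyl]heptane-3,5-dione F5.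
- Under the conditions of step 6, F5 is deprotonated in the same way and should close to 2-[1-(dimethylamino)but-1-en-1-yl]-4,6-bis{[2,4,6-tris(benzyloxy)-3-methylphenyl]methyl}benzene-1,3,5-triol F6.
- The acid work-up hydrolyses this enamine and comes back to the route at 16.

Further compounds
F1 | step 6 | [2,4,6-tris(benzyloxy)-3-methylphenyl]methanol | OCc1c(OCc2ccccc2)c(C)c(OCc2ccccc2)cc1OCc1ccccc1
F2 | step 8 | 1-{3,5-bis[(3-butanimidoyl-2,4,6-trihydroxy-5-methylphenyl)methyl]-2,4,6-trihydroxyphenyl}butan-1-one | CCCC(=N)c1c(O)c(C)c(O)c(Cc2c(O)c(Cc3c(O)c(C)c(O)c(C(=N)CCC)c3O)c(O)c(C(=O)CCC)c2O)c1O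
F3 | step 5 | 1-methoxy-N,N-dimethylbutan-1-iminium methyl sulfate | CCCC(OC)=[N+](C)C.COS(=O)(=O)[O-]
F4 | step 5 | 1,1-dimethoxy-N,N-dimethylbutan-1-amine | CCCC(OC)(OC)N(C)C
F5 | step 5 | 4-[1-(dimethylamino)butylidene]-1,7-bis[2,4,6-tris(benzyloxy)-3-methylphenyl]heptane-3,5-dione | CCCC(N(C)C)=C(C(=O)CCc1c(OCc2ccccc2)c(C)c(OCc2ccccc2)cc1OCc1ccccc1)C(=O)CCc1c(OCc2ccccc2)c(C)c(OCc2ccccc2)cc1OCc1ccccc1
F6 | step 5 | 2-[1-(dimethylamino)but-1-en-1-yl]-4,6-bis{[2,4,6-tris(benzyloxy)-3-methylphenyl]methyl}benzene-1,3,5-triol | CCC=C(N(C)C)c1c(O)c(Cc2c(OCc3ccccc3)c(C)c(OCc3ccccc3)cc2OCc2ccccc2)c(O)c(Cc2c(OCc3ccccc3)c(C)c(OCc3ccccc3)cc2OCc2ccccc2)c1O
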